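All runs stem from a simulated flask for substances that don't exist, noise included.

What struck me in these runs was their slowness: after 30.0 h the teal run still held 59.1% of its electrophile. So the question for each new flask is how fast this reaction falls behind its early pace.

| flask | electrophile | nucleophile | remark | time |
|---|---|---|---|---|
| teal | 0.072 M | 0.11 M | run made earlier |  |
| blue | 0.14 M | 0.11 M | run made earlier |  |
| north-west | 0.10 M | 0.110 M |  | 30 h |
| east | 0.060 M | 0.110 M |  | 8.0 h |

| run | time / h | target / % | electrophile / % |
|---|---|---|---|
| teal | 2.50 | 5.9 | 95.2 |
| teal | 4.00 | 8.0 | 91.2 |
| teal | 6.00 | 13.3 | 87.1 |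
| teal | 10.0 | 19.3 | 80.5 |
| teal | 20.0 | 32.6 | 68.5 |
| teal | 30.0 | 40.5 | 59.1 |
| blue | 2.00 | 3.5 | 95.4 |
| blue | 6.00 | 11.6 | 87.9 |
| blue | 10.0 | 17.2 | 81.9 |
| blue | 15.0 | 22.0 | 77.6 |
| blue | 25.0 | 28.6 | 71.0 |
| blue | 30.0 | 32.0 | 68.2 |

(each reading ± 0.5 percentage points)

- the flask that ends with the higher amount of target, in percent of the electrophile charged, or "neither" when 2 percentage points or less lies between them (north-west / east / neither)
- final target, as a percentage of the electrophile charged, in north-west
- final target, as a percentage of the electrophile charged, in east

- a reading or a percentage of target counts all its forms, free or not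

I built the flask up in steps. With the main step alone and nucleophile held at its charge (pseudo-first-order), blue should match teal in percent at 30.0 h, since both had 0.11 M of nucleophile, yet blue read 32.0%, lower than teal's 40.5%. I then let each target use up one nucleophile; the constant from teal's last reading, 0.185 M⁻¹ h⁻¹, brought blue down to 36.0%, still too high. Nucleophile was never read, so the next step is an inference: each target costs two nucleophiles. The second-order constant reckoned on that cost from the same teal reading is 0.232 M⁻¹ h⁻¹, and it gives blue 31.0%. For the rest, target and electrophile in teal's last reading sum to 99.6%, so I added no further path for the electrophile. These steps took north-west from 40.5% through 38.6% to 36.2%, and my figure for east is 16.8%, so north-west ends higher than east.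

The forecast also said north-west, with 36.5% (34.5% to 38.5%) in north-west and 17% (15.3% to 18.5%) in east. Its grounds differ from mine: it saw the apparent constant fall, which it wrote “suggests product inhibition or reversibility”, where I read a second nucleophile lost.

The flasks gave 36.4% in north-west and 16.7% in east, so north-west ended higher.

    electrophile + nucleophile → acid set free + target (k = 0.230 M⁻¹ h⁻¹)
    nucleophile + acid set free ⇌ protonated nucleophile, settled at all times (K = 430 M⁻¹)
    crystals ⇌ target, rate k3*(cs3 - [target]) while solid is left; crystals form when [target] > cs3 (solubility = 2.20 mM, k = 3.00 h⁻¹)

Neither flask had come to rest. At 30.0 h north-west had 36% of its nucleophile free, and my constant, with nucleophile held at that amount, gives its electrophile a half-life of 76.4 h; east, with 82% free at 8.00 h, gives 33.2 h on the same terms. The same constant gives 52.7% for a flask like east with 0.44 M of nucleophile, which held 52.4% target at 8.00 h. Left ten times as long, east rose to 65.5%, where I reckon 65.0%, and north-west rose to 65.3%, with 3.53% of its nucleophile free.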